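**Retrosynthetic overview**

- Target ⇒ bis(hydroxyquinone) (methoxide addition/re-oxidation at the single free CH of each ring) ⇒ unsymmetrical bis-resorcinol (Fremy oxidation). The resorcinol with the chain between its two OH groups becomes ring A (OMe next to C-methyl, OH next to chain). The resorcinol with the methyl between its OH groups becomes ring B (OMe next to chain, OH next to C-methyl).
- Bis-resorcinol ⇒ bis-resorcylate diester (double saponification/decarboxylation).
- Ring A (formed second) ⇒ open-chain 4-alkyl-3,5,7-triketo ester, closed by polyketide-type C2→C7 aldol aromatisation; the chain is assembled in one flask from the ω-bromide, methyl acetoacetate dianion and diketene.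
- Ring B (formed first) ⇒ open-chain 4-methyl-3,5,7-triketo ester, closed by the same aldol aromatisation; made from ω-pentadecalactone (acyl "starter") and the trianion of methyl 4-methyl-3,5-dioxohexanoate.
- Order: ring B → OH to Br → ring A → decarboxylation → both quinones → both OMe groups.

Assumption: the target has no stereocentre or other stereogenic element, so it is achiral and there is no enantiomer to select; the SMILES is taken literally, i.e. the two quinone rings are regioisomeric.

**Route**

Step 1
Reactants: 1 3-methylpentane-2,4-dione; 2 dimethyl carbonate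
Product: 3 methyl 4-methyl-3,5-dioxohexanoate (racemic, enolisable C4)
Conditions: 1 (2 equiv), LDA (4 equiv), THF, 0 °C; 2 (1 equiv), 0 °C → rt; aq. HCl
Reagents that add atoms: none
Why: Hauser–Harris C-acylation (Claisen type) – the 1,3-dianion of the β-diketone reacts only through its terminal carbanion with the non-enolisable carbonate, and the second equivalent of dianion stores the more acidic product as its salt.

Step 2
Reactants: 3 methyl 4-methyl-3,5-dioxohexanoate; 4 oxacyclohexadecan-2-one (ω-pentadecalactone)
Product: 6 methyl 2,4-dihydroxy-6-(14-hydroxytetradecyl)-3-methylbenzoate, via open-chain hydroxy tetraketide 5 (not isolated)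
Conditions: 3 (2.2 equiv), LDA (6.8 equiv), THF, 0 °C; 4 (1 equiv), 0 °C → rt; H2O/MeOH, rt, 2 h (LiOH formed in situ); 2 M HCl
Reagents that add atoms: none
Why: Harris-type Claisen acylation of the terminal (C6) carbanion of the diketo-ester trianion by the lactone carbonyl gives the 3,5,7-triketo ester, whose doubly activated C2 methylene closes onto the C7 ketone (intramolecular aldol condensation, the ring closure of resorcylate-forming polyketide synthases) and aromatises on acidification; the racemic C4 centre disappears.

Step 3
Reactants: 6 methyl 2,4-dihydroxy-6-(14-hydroxytetradecyl)-3-methylbenzoate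
Product: 7 methyl 6-(14-bromotetradecyl)-2,4-dihydroxy-3-methylbenzoate
Conditions: CBr4 (1.3 equiv), PPh3 (1.3 equiv), CH2Cl2, 0 °C → rt
Reagents that add atoms: carbon tetrabromide, BrC(Br)(Br)Br
Why: Appel reaction – SN2 displacement of the primary alkoxyphosphonium by bromide; the phenols (sp2 carbon, no SN2) and the hydrogen-bonded ester are not touched.

Step 4
Reactants: 7 methyl 6-(14-bromotetradecyl)-2,4-dihydroxy-3-methylbenzoate; 8 methyl acetoacetate; 9 diketene (4-methylideneoxetan-2-one)
Product: 12 methyl 3-[14-(3,5-dihydroxy-2-methoxycarbonyl-4-methylphenyl)tetradecyl]-2,4-dihydroxy-6-methylbenzoate, via chain keto ester 10 (not isolated), via open-chain tetraketide diester 11 (not isolated)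
Conditions: 7, LDA (2.0 equiv), THF–DMPU, −78 °C; add to dianion of 8 (1.2 equiv, from 8 + 2.4 equiv LDA), 0 °C, 1 h; LDA (1.2 equiv), 0 °C, 30 min; 9 (1.3 equiv), −78 °C; H2O/MeOH, rt, 2 h; 2 M HCl
Reagents that add atoms: none
Why: Proposed new method: one-flask alkylative assembly of a 4-alkyl tetraketide – Huckin–Weiler γ-alkylation of the acetoacetate dianion by the primary bromide, regeneration of the dianion at the now secondary γ-carbon, C-acetoacetylation of that carbanion by acyl attack on the strained enol lactone diketene (enolate leaving group, no by-product), then the same C2→C7 aldol aromatisation as in step 2, which places the chain between the two phenolic oxygens; the closest known reactions are Weiler's sequential γ-functionalisation of β-keto ester dianions, Harris acylation of polyanions with β-keto ester salts and the base-mediated acetoacetate/diketene route to orsellinates; the racemic C4 centre of 11 disappears.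

Step 5
Reactants: 12 methyl 3-[14-(3,5-dihydroxy-2-methoxycarbonyl-4-methylphenyl)tetradecyl]-2,4-dihydroxy-6-methylbenzoate
Product: 14 the bis-resorcinol 2-[14-(3,5-dihydroxy-4-methylphenyl)tetradecyl]-5-methylbenzene-1,3-diol, via bis-resorcylic diacid 13 (not isolated)
Conditions: KOH (excess), DMSO/H2O, 110 °C, Ar; then 3 M HCl, 90 °C
Reagents that add atoms: none
Why: Ester saponification followed by acid-promoted protodecarboxylation (ipso-protonation of the electron-rich β-resorcylic acids), the chemical counterpart of the decarboxylation in alkylresorcinol biosynthesis.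

Step 6
Reactants: 14 2-[14-(3,5-dihydroxy-4-methylphenyl)tetradecyl]-5-methylbenzene-1,3-diol
Product: 15 3-hydroxy-2-[14-(5-hydroxy-4-methyl-3,6-dioxocyclohexa-1,4-dien-1-yl)tetradecyl]-5-methylcyclohexa-2,5-diene-1,4-dione
Conditions: (KSO3)2NO (4.5 equiv), KH2PO4 buffer, H2O/acetone (Aliquat 336 if needed), 0 °C → rt
Reagents that add atoms: potassium nitrosodisulfonate (Fremy's salt), [K+].[K+].[O-]S(=O)(=O)N([O])S(=O)(=O)[O-]
Why: Teuber oxidation – the nitroxide abstracts a phenolic hydrogen and a second equivalent delivers oxygen to the only kind of free ring position (para to one OH, ortho to the other, the two being equivalent in each ring), so each resorcinol gives one 2-hydroxy-1,4-benzoquinone whose single ring CH lies next to the C-methyl carbon in one ring and next to the chain carbon in the other.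

Step 7
Reactants: 15 3-hydroxy-2-[14-(5-hydroxy-4-methyl-3,6-dioxocyclohexa-1,4-dien-1-yl)tetradecyl]-5-methylcyclohexa-2,5-diene-1,4-dione
Product: 17 the target 2-hydroxy-3-[14-(5-hydroxy-2-methoxy-4-methyl-3,6-dioxocyclohexa-1,4-dien-1-yl)tetradecyl]-5-methoxy-6-methylcyclohexa-2,5-diene-1,4-dione, via bis-hydroquinone 16 (not isolated)
Conditions: NaOMe (6 equiv), dry MeOH, O2 (1 atm), 0 °C → rt; cold aq. HCl
Reagents that add atoms: sodium methoxide, C[O-].[Na+]
Why: Proposed new method: oxidative nucleophilic methoxylation – in each hydroxyquinone anion the O⁻–C=C–C=O vinylogous carboxylate deactivates one carbonyl, so methoxide adds in Michael fashion to the single unsubstituted ring carbon (β to the other carbonyl) and the hydroquinone formed is re-oxidised by O2, which fixes OMe next to C-methyl in ring A and next to the chain in ring B; the closest known reactions are the alkoxylation of quinones by alcohol addition/re-oxidation and the conversion of hydroxyquinones into 2,5-dihydroxyquinones in aerated alkali.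

**Compound list**

1 | 3-methylpentane-2,4-dione (achiral) | CC(=O)C(C)C(C)=O | starting material
2 | dimethyl carbonate | COC(=O)OC | starting material
3 | methyl 4-methyl-3,5-dioxohexanoate (racemic) | CC(=O)C(C)C(=O)CC(=O)OC | intermediate
4 | oxacyclohexadecan-2-one (ω-pentadecalactone) | O=C1CCCCCCCCCCCCCCO1 | starting material
5 | methyl 21-hydroxy-4-methyl-3,5,7-trioxohenicosanoate (racemic) | OCCCCCCCCCCCCCCC(=O)CC(=O)C(C)C(=O)CC(=O)OC | intermediate (not isolated)
6 | methyl 2,4-dihydroxy-6-(14-hydroxytetradecyl)-3-methylbenzoate | COC(=O)c1c(O)c(C)c(O)cc1CCCCCCCCCCCCCCO | intermediate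
7 | methyl 6-(14-bromotetradecyl)-2,4-dihydroxy-3-methylbenzoate | COC(=O)c1c(O)c(C)c(O)cc1CCCCCCCCCCCCCCBr | intermediate
8 | methyl acetoacetate (methyl 3-oxobutanoate) | CC(=O)CC(=O)OC | starting material
9 | diketene (4-methylideneoxetan-2-one) | C=C1CC(=O)O1 | starting material
10 | methyl 18-(3,5-dihydroxy-2-methoxycarbonyl-4-methylphenyl)-3-oxooctadecanoate | COC(=O)CC(=O)CCCCCCCCCCCCCCCc1cc(O)c(C)c(O)c1C(=O)OC | intermediate (not isolated)
11 | methyl 4-[14-(3,5-dihydroxy-2-methoxycarbonyl-4-methylphenyl)tetradecyl]-3,5,7-trioxooctanoate (racemic) | COC(=O)CC(=O)C(CCCCCCCCCCCCCCc1cc(O)c(C)c(O)c1C(=O)OC)C(=O)CC(C)=O | intermediate (not isolated)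
12 | methyl 3-[14-(3,5-dihydroxy-2-methoxycarbonyl-4-methylphenyl)tetradecyl]-2,4-dihydroxy-6-methylbenzoate | COC(=O)c1c(C)cc(O)c(CCCCCCCCCCCCCCc2cc(O)c(C)c(O)c2C(=O)OC)c1O | intermediate
13 | 3-[14-(2-carboxy-3,5-dihydroxy-4-methylphenyl)tetradecyl]-2,4-dihydroxy-6-methylbenzoic acid | OC(=O)c1c(C)cc(O)c(CCCCCCCCCCCCCCc2cc(O)c(C)c(O)c2C(=O)O)c1O | intermediate (not isolated)
14 | 2-[14-(3,5-dihydroxy-4-methylphenyl)tetradecyl]-5-methylbenzene-1,3-diol | Cc1cc(O)c(CCCCCCCCCCCCCCc2cc(O)c(C)c(O)c2)c(O)c1 | intermediate
15 | 3-hydroxy-2-[14-(5-hydroxy-4-methyl-3,6-dioxocyclohexa-1,4-dien-1-yl)tetradecyl]-5-methylcyclohexa-2,5-diene-1,4-dione | CC1=CC(=O)C(CCCCCCCCCCCCCCC2=CC(=O)C(C)=C(O)C2=O)=C(O)C1=O | intermediate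
16 | 3-[14-(2,3,5-trihydroxy-6-methoxy-4-methylphenyl)tetradecyl]-5-methoxy-6-methylbenzene-1,2,4-triol | COc1c(C)c(O)c(O)c(CCCCCCCCCCCCCCc2c(OC)c(O)c(C)c(O)c2O)c1O | intermediate (not isolated)
17 | 2-hydroxy-3-[14-(5-hydroxy-2-methoxy-4-methyl-3,6-dioxocyclohexa-1,4-dien-1-yl)tetradecyl]-5-methoxy-6-methylcyclohexa-2,5-diene-1,4-dione (achiral) | COC1=C(C)C(=O)C(O)=C(CCCCCCCCCCCCCCC2=C(OC)C(=O)C(C)=C(O)C2=O)C1=O | target

**Summary**

Total step count: 7. Longest linear sequence: 7 (steps 1–7 lie on one line; 6 steps from ω-pentadecalactone 4).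

**Steps most likely to fail and their fallbacks**

Step 4 (the hindered secondary carbanion may deprotonate diketene instead of being acylated, and the polyanionic mixture may give retro-Claisen or Claisen-type by-products). The fallback sets out from 7 and comes back at 12. The alkylation of 7 with the dianion of 8 is stopped after the first stage and the keto ester 10 is isolated. Ring A is then built by a different ring-forming logic, the Michael–Claisen annulation used for dialkylresorcinols. Treating 10 with methyl (E)-crotonate and NaOMe in MeOH at reflux adds C2 of the keto ester to the crotonate, and the chain-bearing C4 then closes onto the crotonate ester. This gives methyl 3-[14-(3,5-dihydroxy-2-methoxycarbonyl-4-methylphenyl)tetradecyl]-6-methyl-2,4-dioxocyclohexane-1-carboxylate F2 (mixture of diastereomers and enol forms), which is dehydrogenated (10% Pd/C, p-cymene, reflux) to 12.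

Step 7 (methoxide addition to an anionic quinone may be slow, and peroxide formed during re-oxidation may degrade the hydroxyquinones). The fallback sets out from 15 and comes back at 17 and avoids any redox step. Bromine (2.1 equiv, AcOH/CHCl3, rt) substitutes the single ring CH of each quinone by addition/dehydrobromination to give 6-bromo-2-[14-(2-bromo-5-hydroxy-4-methyl-3,6-dioxocyclohexa-1,4-dien-1-yl)tetradecyl]-3-hydroxy-5-methylcyclohexa-2,5-diene-1,4-dione F3. NaOMe in MeOH (0 °C → rt) then replaces each vinylic bromide by methoxide through addition–elimination to give 17.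

Step 2 (the trianion may enolise the lactone rather than be acylated, and the 4-methyl tetraketide may partly cyclise in the Claisen sense). The fallback sets out from 4 and comes back at 6 and reverses the polarity of the chain extension. The lactone 4 is opened with the lithium enolate of methyl acetate (LDA, MeOAc, THF, −78 °C) to methyl 17-hydroxy-3-oxoheptadecanoate F1. F1, as its salt, is then acylated at its ester carbonyl by the γ-carbanion of the dianion of commercial methyl 3-oxopentanoate (NaH, n-BuLi, THF, 0 °C → rt). This gives the same tetraketide 5, which is cyclised and aromatised as in step 2 to 6.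

**Further compounds**

F1 | step 2 | methyl 17-hydroxy-3-oxoheptadecanoate | COC(=O)CC(=O)CCCCCCCCCCCCCCO
F2 | step 4 | methyl 3-[14-(3,5-dihydroxy-2-methoxycarbonyl-4-methylphenyl)tetradecyl]-6-methyl-2,4-dioxocyclohexane-1-carboxylate (mixture of diastereomers) | COC(=O)C1C(C)CC(=O)C(CCCCCCCCCCCCCCc2cc(O)c(C)c(O)c2C(=O)OC)C1=O
F3 | step 7 | 6-bromo-2-[14-(2-bromo-5-hydroxy-4-methyl-3,6-dioxocyclohexa-1,4-dien-1-yl)tetradecyl]-3-hydroxy-5-methylcyclohexa-2,5-diene-1,4-dione | CC1=C(Br)C(=O)C(CCCCCCCCCCCCCCC2=C(Br)C(=O)C(C)=C(O)C2=O)=C(O)C1=O
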